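**Strategy**

The cyclohexadienone ring is made from a cyclopentane: its butanoyl-bearing carbon C2 is inserted last, between C1 and C3. In the key step 1-diazopentan-2-one inserts its CH(COPr) carbon into the CO–CO bond of an (R)-3-methyl-3-prenylcyclopentane-1,2,4-trione, giving the complete 2-acyl-cyclohexane-1,3,5-trione in one operation. The step exploits that quaternary C4 is stereogenic only because the C3/C2 (acyl) and C5/C6 (arylmethyl) flanks differ: in the precursor this difference is stored as vicinal dione versus CH2, and the centre is set earlier by CBS desymmetrisation of 2-methyl-2-prenylcyclopentane-1,3-dione. A reductive Knoevenagel alkylation with a regiodefined aryl aldehyde then forms the methylene bridge.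

Key step: step 7

Remark on the chemistry: the enolised β-di- and β-triketones are each written as one tautomer, and CIP descriptors refer to the tautomer drawn; the sense of induction in step 2 is assigned from the standard CBS model, not from a measurement.

**Route**

Step 1
Reactants: 1 2-methylcyclopentane-1,3-dione; 2 1-bromo-3-methylbut-2-ene (prenyl bromide)
Product: 3 2-methyl-2-(3-methylbut-2-en-1-yl)cyclopentane-1,3-dione
Conditions: NaOH (1 M aq., 1.0 equiv), 2 (1.5 equiv), rt, 24 h
Reagents that add atoms: none
Why: C-alkylation of the stabilised enolate of a 2-substituted cyclic 1,3-diketone with an allylic bromide in water, where hydrogen bonding to the enolate oxygens favours C- over O-alkylation; the product is achiral and its quaternary carbon is prochiral.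

Step 2
Reactants: 3 2-methyl-2-(3-methylbut-2-en-1-yl)cyclopentane-1,3-dione
Product: 4 (2R,3R)-3-hydroxy-2-methyl-2-(3-methylbut-2-en-1-yl)cyclopentan-1-one
Conditions: (S)-2-methyl-CBS-oxazaborolidine (20 mol%), catecholborane (1.1 equiv), toluene, −78 → −60 °C; MeOH quench; chromatography
Reagents that add atoms: none
Why: Corey–Bakshi–Shibata reduction used as a desymmetrisation of enantiotopic carbonyl groups: with the quaternary carbon as the large group the (S)-catalyst should give the (R)-carbinol, hydride enters anti to the larger prenyl group, and together these preferences select the carbonyl whose reduction makes C2 (R); the minor (2S,3R) diastereomer (hydride syn to prenyl) is removed by chromatography, which is what secures the enantiopurity of the quaternary centre.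

Step 3
Reactants: 4 (2R,3R)-3-hydroxy-2-methyl-2-(3-methylbut-2-en-1-yl)cyclopentan-1-one
Product: 5 (2R,3R)-2-methyl-2-(3-methylbut-2-en-1-yl)-3-(triethylsilyloxy)cyclopentan-1-one
Conditions: TESCl (1.3 equiv), imidazole (2 equiv), DMF, 0 °C → rt
Reagents that add atoms: chlorotriethylsilane, CC[Si](CC)(CC)Cl
Why: Standard silylation of a secondary alcohol; it blocks retro-aldol opening of the β-hydroxy ketone under the basic conditions of step 4.

Step 4
Reactants: 5 (2R,3R)-2-methyl-2-(3-methylbut-2-en-1-yl)-3-(triethylsilyloxy)cyclopentan-1-one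
Product: 7 (2R,3R)-3,5-dihydroxy-2-methyl-2-(3-methylbut-2-en-1-yl)cyclopentan-1-one (C5 epimers), via silylated α-hydroxy ketone 6 (not isolated)
Conditions: NaHMDS (1.2 equiv), THF, −78 °C; 2-(phenylsulfonyl)-3-phenyloxaziridine (1.4 equiv), −78 °C; then 1 M HCl, THF, 0 °C → rt
Reagents that add atoms: 2-(phenylsulfonyl)-3-phenyloxaziridine (Davis oxaziridine), O=S(=O)(c1ccccc1)N1OC1c1ccccc1
Why: Enolate hydroxylation with an N-sulfonyloxaziridine (Davis oxidation) at C5, the only enolisable α-position because C2 is quaternary, followed by acid cleavage of the silyl ether; the C5 configuration is irrelevant because this carbon becomes a carbonyl in step 5.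

Step 5
Reactants: 7 (2R,3R)-3,5-dihydroxy-2-methyl-2-(3-methylbut-2-en-1-yl)cyclopentan-1-one
Product: 8 (R)-3-methyl-3-(3-methylbut-2-en-1-yl)cyclopentane-1,2,4-trione
Conditions: Dess–Martin periodinane (2.5 equiv), NaHCO3, CH2Cl2, 0 °C → rt; acidic extractive work-up (no strong aqueous base)
Reagents that add atoms: none
Why: Dess–Martin oxidation of the secondary alcohol and of the α-ketol in one operation should give the vicinal dione next to the quaternary carbon; that carbon has no α-hydrogen and cannot epimerise, and the carbinol stereocentre that differentiated the two carbonyls is expended here by design.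

Step 6
Reactants: 9 butanoyl chloride
Product: 10 1-diazopentan-2-one
Conditions: CH2N2 (2.5 equiv), Et2O, 0 °C
Reagents that add atoms: diazomethane, C=[N+]=[N-]
Why: Acylation of diazomethane by an acid chloride (first stage of the Arndt–Eistert sequence), the second equivalent of diazomethane taking up HCl.

Step 7
Reactants: 8 (R)-3-methyl-3-(3-methylbut-2-en-1-yl)cyclopentane-1,2,4-trione; 10 1-diazopentan-2-one
Product: 12 (R)-2-butanoyl-3,5-dihydroxy-4-methyl-4-(3-methylbut-2-en-1-yl)cyclohexa-2,5-dien-1-one, via chloro(methyl)aluminium enolate 11 (not isolated)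
Conditions: Me2AlCl (1.1 equiv), CH2Cl2, −78 °C, 20 min; then 10 (1.5 equiv, added over 1 h), −78 → 0 °C; cold 1 M HCl
Reagents that add atoms: none
Why: The aluminium enolate 11 has no acidic O–H (which would protonate the diazo ketone and lead to O-alkylation) and holds the aluminium in a five-membered chelate between the C1 enolate oxygen and the C2 carbonyl of 8, the only carbonyl not part of the vinylogous carboxylate; the diazo carbon of 10 adds to this carbonyl and the β-oxido diazonium loses N2 with 1,2-shift of the sp2 carbon C1 rather than of the tertiary alkyl carbon C3. The closest known reaction is the Lewis-acid-promoted diazo–carbonyl homologation (Büchner–Curtius–Schlotterbeck type) in its ring-enlarging form known for cyclic vicinal diketones, which gives 1,3-diketones by insertion of the diazo carbon between the two carbonyls. No ring is closed by cyclisation: the five-membered ring becomes six-membered when the C1–C2 bond of 8 is replaced by C1–CH(COPr)–C2 in a suprafacial 1,2-shift. No stereocentre is created (the new C2 of 12 is an enolised tricarbonyl carbon) and the quaternary carbon keeps all four bonds, so the configuration set in step 2 is carried over unchanged. The step needs carbonyl selectivity (secured by the enolate, which deactivates the C4 carbonyl, and by the chelate), migration selectivity (secured by the higher migratory aptitude of the enolate sp2 carbon over tert-alkyl) and mono-insertion (secured because 12 is no longer a vicinal dione).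

Step 8
Reactants: 13 2,4,6-trihydroxybenzaldehyde
Product: 14 2,6-dihydroxy-4-methoxybenzaldehyde
Conditions: Me2SO4 (1.0 equiv), K2CO3 (1.0 equiv), acetone, 0 °C → rt
Reagents that add atoms: dimethyl sulfate, COS(=O)(=O)OC
Why: Williamson methylation of the most acidic phenol, the 4-OH para to the formyl group, while the two ortho hydroxyls are hydrogen-bonded to the aldehyde and react more slowly; one equivalent of a hard methylating agent limits di- and C-methylation.

Step 9
Reactants: 14 2,6-dihydroxy-4-methoxybenzaldehyde
Product: 15 3-butanoyl-2,6-dihydroxy-4-methoxybenzaldehyde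
Conditions: butanoic anhydride (1.5 equiv), BF3·OEt2 (excess), 60 °C; then aq. NaOAc/MeOH, reflux (hydrolysis of boron chelates)
Reagents that add atoms: butanoic anhydride, CCCC(=O)OC(=O)CCC
Why: Friedel–Crafts acylation (O-acylation and Fries-type shift in BF3) of the phloroglucinol ring, whose only free positions C3 and C5 are equivalent by symmetry so that the regiochemistry is unambiguous; BF3, unlike AlCl3, should leave the aryl methyl ether intact.

Step 10
Reactants: 12 (R)-2-butanoyl-3,5-dihydroxy-4-methyl-4-(3-methylbut-2-en-1-yl)cyclohexa-2,5-dien-1-one; 15 3-butanoyl-2,6-dihydroxy-4-methoxybenzaldehyde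
Product: 17 (4R)-2-butanoyl-6-[(3-butanoyl-2,6-dihydroxy-4-methoxyphenyl)methyl]-3,5-dihydroxy-4-methyl-4-(3-methylbut-2-en-1-yl)cyclohexa-2,5-dien-1-one, via Knoevenagel alkylidene 16 (not isolated)
Conditions: Hantzsch ester (1.2 equiv), L-proline (20 mol%), CH2Cl2, rt
Reagents that add atoms: none
Why: Three-component reductive alkylation (Knoevenagel condensation, then Hantzsch ester transfer hydrogenation of the alkylidene) at C6, the only unsubstituted nucleophilic carbon of 12; it forms the methylene bridge without homodimers and with the aryl regiochemistry fixed by the aldehyde, and no stereocentre is formed or touched.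

**Compound list**

1 | 2-methylcyclopentane-1,3-dione | CC1C(=O)CCC1=O | starting material
2 | 1-bromo-3-methylbut-2-ene (prenyl bromide) | CC(C)=CCBr | starting material
3 | 2-methyl-2-(3-methylbut-2-en-1-yl)cyclopentane-1,3-dione | CC(C)=CCC1(C)C(=O)CCC1=O | intermediate
4 | (2R,3R)-3-hydroxy-2-methyl-2-(3-methylbut-2-en-1-yl)cyclopentan-1-one | CC(C)=CC[C@@]1(C)C(=O)CC[C@H]1O | intermediate
5 | (2R,3R)-2-methyl-2-(3-methylbut-2-en-1-yl)-3-(triethylsilyloxy)cyclopentan-1-one | CC(C)=CC[C@@]1(C)C(=O)CC[C@H]1O[Si](CC)(CC)CC | intermediate
6 | (2R,3R)-5-hydroxy-2-methyl-2-(3-methylbut-2-en-1-yl)-3-(triethylsilyloxy)cyclopentan-1-one, C5 epimers, not isolated | CC(C)=CC[C@@]1(C)C(=O)C(O)C[C@H]1O[Si](CC)(CC)CC | intermediate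
7 | (2R,3R)-3,5-dihydroxy-2-methyl-2-(3-methylbut-2-en-1-yl)cyclopentan-1-one, C5 epimers | CC(C)=CC[C@@]1(C)C(=O)C(O)C[C@H]1O | intermediate
8 | (R)-3-methyl-3-(3-methylbut-2-en-1-yl)cyclopentane-1,2,4-trione | CC(C)=CC[C@@]1(C)C(=O)C(=O)CC1=O | intermediate
9 | butanoyl chloride | CCCC(=O)Cl | starting material
10 | 1-diazopentan-2-one | CCCC(=O)C=[N+]=[N-] | intermediate
11 | chloro(methyl)aluminium enolate of 8 (O–Al on C1, chelated to the C2 carbonyl), not isolated | C[Al](Cl)OC1=CC(=O)[C@@](C)(CC=C(C)C)C1=O | intermediate
12 | (R)-2-butanoyl-3,5-dihydroxy-4-methyl-4-(3-methylbut-2-en-1-yl)cyclohexa-2,5-dien-1-one | CCCC(=O)C1=C(O)[C@](C)(CC=C(C)C)C(O)=CC1=O | intermediate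
13 | 2,4,6-trihydroxybenzaldehyde | O=Cc1c(O)cc(O)cc1O | starting material
14 | 2,6-dihydroxy-4-methoxybenzaldehyde | COc1cc(O)c(C=O)c(O)c1 | intermediate
15 | 3-butanoyl-2,6-dihydroxy-4-methoxybenzaldehyde | CCCC(=O)c1c(OC)cc(O)c(C=O)c1O | intermediate
16 | Knoevenagel alkylidene of 12 and 15 (exocyclic C6=CH–Ar, E/Z not defined; quaternary centre unchanged in space, formally S in this tautomer), not isolated | CCCC(=O)C1=C(O)[C@](C)(CC=C(C)C)C(=O)C(=Cc2c(O)cc(OC)c(C(=O)CCC)c2O)C1=O | intermediate
17 | (4R)-2-butanoyl-6-[(3-butanoyl-2,6-dihydroxy-4-methoxyphenyl)methyl]-3,5-dihydroxy-4-methyl-4-(3-methylbut-2-en-1-yl)cyclohexa-2,5-dien-1-one | CCCC(=O)C1=C(O)[C@](C)(CC=C(C)C)C(O)=C(Cc2c(O)cc(OC)c(C(=O)CCC)c2O)C1=O | target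

**Step count**

Total steps: 10. Longest linear sequence: 7 (steps 1, 2, 3, 4, 5, 7, 10).

**Steps most likely to fail**

1. Step 7 (ring expansion). What may go wrong: protonation of the diazo ketone by residual enol O–H with O-alkylation, chloride transfer from aluminium to the diazo ketone, sluggish addition to the chelated carbonyl, or migration of the quaternary carbon instead of the sp2 carbon. Fallback (sets out from 6, returns at 12): the insertion is split into an anionic C–C bond formation and a separate rhodium-carbenoid 1,2-shift on a substrate without acidic protons. Compound 6 is isolated by neutral work-up and oxidised (Dess–Martin periodinane) to (4R,5R)-2-hydroxy-5-methyl-5-(3-methylbut-2-en-1-yl)-4-(triethylsilyloxy)cyclopent-2-en-1-one F1. Silylation (TESOTf, Et3N, CH2Cl2, −78 °C) should give the bis-silyl 2-silyloxy enone F2. The lithium derivative of 10 (LDA, THF, −78 °C) is added to the enone carbonyl to give the α-diazo-β-hydroxy ketone F3. Rh2(OAc)4 (1 mol%, CH2Cl2, rt) should then induce loss of N2 and 1,2-shift of the silyloxyvinyl carbon to give the ring-expanded (5R,6R)-2-butanoyl-6-methyl-6-(3-methylbut-2-en-1-yl)-3,5-bis(triethylsilyloxy)cyclohex-3-en-1-one F4. HF·pyridine removes both silyl groups to give the hydroxy triketone F5, and Dess–Martin oxidation of its secondary alcohol gives 12.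

2. Step 10 (methylene bridge). What may go wrong: slow or reversible condensation of the hindered, hydrogen-bonded aldehyde, or consumption of the alkylidene by a second Michael addition or by cyclisation onto the ortho phenol before it is reduced. Fallback (sets out from 15, returns at 17): the reduction is done before the C–C bond is formed. Reductive amination of 15 (Me2NH, NaBH(OAc)3, 1,2-dichloroethane, rt) should give the Mannich-type base 1-[3-(dimethylaminomethyl)-2,4-dihydroxy-6-methoxyphenyl]butan-1-one F6. Heating F6 with 12 (toluene, 100 °C) releases dimethylamine and generates the ortho-quinone methide, which is trapped by conjugate addition of C6 of 12 to give 17.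

3. Step 9 (C-acylation of the formylated ring). What may go wrong: incomplete acylation of the aldehyde-deactivated ring, condensation at the aldehyde under Lewis acid, or loss of the methyl ether. Fallback (sets out from 14, returns at 15): the acyl group is attached to oxygen first and moved to carbon without Lewis acid. Mono-O-acylation of 14 (butanoyl chloride, 1.0 equiv, pyridine, CH2Cl2, 0 °C) gives 2-formyl-3-hydroxy-5-methoxyphenyl butanoate F7. Photo-Fries rearrangement (254 nm, MeCN) should then give 15; ortho and para shift lead to the same compound because C3 and C5 of 14 are equivalent.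

**Further compounds**

F1 | step 7 | (4R,5R)-2-hydroxy-5-methyl-5-(3-methylbut-2-en-1-yl)-4-(triethylsilyloxy)cyclopent-2-en-1-one | CC(C)=CC[C@@]1(C)C(=O)C(O)=C[C@H]1O[Si](CC)(CC)CC
F2 | step 7 | (4R,5R)-5-methyl-5-(3-methylbut-2-en-1-yl)-2,4-bis(triethylsilyloxy)cyclopent-2-en-1-one | CC(C)=CC[C@@]1(C)C(=O)C(O[Si](CC)(CC)CC)=C[C@H]1O[Si](CC)(CC)CC
F3 | step 7 | 1-diazo-1-[(4R,5R)-1-hydroxy-5-methyl-5-(3-methylbut-2-en-1-yl)-2,4-bis(triethylsilyloxy)cyclopent-2-en-1-yl]pentan-2-one (C1 epimers) | CC(C)=CC[C@@]1(C)C(O)(C(=[N+]=[N-])C(=O)CCC)C(O[Si](CC)(CC)CC)=C[C@H]1O[Si](CC)(CC)CC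
F4 | step 7 | (5R,6R)-2-butanoyl-6-methyl-6-(3-methylbut-2-en-1-yl)-3,5-bis(triethylsilyloxy)cyclohex-3-en-1-one | CC(C)=CC[C@@]1(C)C(=O)C(C(=O)CCC)C(O[Si](CC)(CC)CC)=C[C@H]1O[Si](CC)(CC)CC
F5 | step 7 | (5R,6R)-2-butanoyl-5-hydroxy-6-methyl-6-(3-methylbut-2-en-1-yl)cyclohexane-1,3-dione | CC(C)=CC[C@@]1(C)C(=O)C(C(=O)CCC)C(=O)C[C@H]1O
F6 | step 10 | 1-[3-(dimethylaminomethyl)-2,4-dihydroxy-6-methoxyphenyl]butan-1-one | CCCC(=O)c1c(OC)cc(O)c(CN(C)C)c1O
F7 | step 9 | 2-formyl-3-hydroxy-5-methoxyphenyl butanoate | CCCC(=O)Oc1cc(OC)cc(O)c1C=O
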